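Look at the delta run: by its last readings the target has nearly stopped rising, with most of the starting material unaccounted for as target.

the same everywhere: partner 1.05 equiv
- eta: starting material 1 M; second substrate 0.50 equiv; third substrate 2 equiv; protic impurity 0.14 M; temperature 85 °C; run made earlier
- delta: starting material 1 M; second substrate 0.50 equiv; third substrate 2 equiv; protic impurity 0.22 M; temperature 110 °C; run made earlier
- north: starting material 1.0 M; second substrate 0.500 equiv; third substrate 2.00 equiv; protic impurity 0.100 M; temperature 110 °C; time 12 h
- east: starting material 1.0 M; second substrate 0.500 equiv; third substrate 2.00 equiv; protic impurity 0.100 M; at 130 °C until 4.0 h, from then on at 90 °C; time 12 h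
- north-west: starting material 1.0 M; second substrate 0.500 equiv; third substrate 2.00 equiv; protic impurity 0.100 M; temperature 130 °C; time 12 h
- south: starting material 1.0 M; second substrate 0.500 equiv; third substrate 2.00 equiv; protic impurity 0.100 M; temperature 90 °C; time 12 h

| run | time / h | target / % |
|---|---|---|
| eta | 5.00 | 5.6 |
| eta | 10.0 | 10.4 |
| eta | 15.0 | 13.5 |
| eta | 20.0 | 16.7 |
| eta | 30.0 | 20.5 |
| delta | 0.500 | 4.0 |
| delta | 1.33 | 9.9 |
| delta | 2.50 | 13.5 |
| delta | 4.00 | 17.8 |
| delta | 6.00 | 20.6 |
| delta | 8.00 | 21.7 |
| delta | 10.0 | 22.4 |

(each reading ± 0.3 percentage points)



1. which flask leads in amount of target, in percent of the starting material charged ("all alike" within 1.5 percentage points) (north / east / north-west / south / all alike)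
2. how much target is there at the end, in percent of the starting material charged: north
3. how much target is there at the end, in percent of the starting material charged: east
4. how much target is there at the end, in percent of the starting material charged: north-west
5. how much target is there at the end, in percent of the starting material charged: south

So for a run that flattens as delta does, you can estimate the final amount from its last gains. Delta's last readings are equally spaced, and I take each gain to be a fixed fraction of the one before, here 0.636. Add up the gains still to come and you get a plateau of 23.6 %. The same fraction gives a half-time, the time in which half of the remaining gain arrives: 3.07 h for delta.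

I take partner to be the limiting reagent, with the other substrates competing for it. That is my assumption, since the readings show target only. Then the number to carry is the partner yield, the final target per equivalent of partner charged: 22.5 % in delta.

The eta run, reckoned the same way, has a gain fraction of 0.603, a plateau of 26.3 %, a half-time of 13.7 h and a partner yield of 25.0 %. With 0.3 percentage points on each reading, these are rough. Eta's yield is higher than delta's, but eta is both colder and lower in [protic impurity], so the two runs cannot separate these. My bet is on temperature.

That gives my reckoning. North, at delta's temperature, should reach 22.1 % by the end. North-west should finish below delta's plateau, being hotter. East should match north-west, since delta's half-time is already shorter than east's hot stretch. South, reckoned on eta's figures, should reach about 12.0 %, and somewhat more because it is a little warmer. So I put north in the lead.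

The forecast differs. It names north-west as the leader, with 33 % for north, 36.5 % for east, 37 % for north-west and 17.5 % for south. Its ground is: “Cutting the impurity to 0.10 M should lift the plateaus”.

    starting material + partner → target (k = 3.10 × 10⁻⁴ M⁻¹ min⁻¹, Ea = 91.0 kJ mol⁻¹)
    second substrate + partner → second product (k = 2.30 × 10⁻⁴ M⁻¹ min⁻¹, Ea = 113 kJ mol⁻¹)
    third substrate + partner → third product (k = 3.30 × 10⁻⁴ M⁻¹ min⁻¹, Ea = 110 kJ mol⁻¹)
    partner → decomposed reagent (k = 7.90 × 10⁻⁵ min⁻¹, Ea = 117 kJ mol⁻¹)
    third substrate + protic impurity → quenched substrate (k = 0.00540 M⁻¹ min⁻¹, Ea = 83.0 kJ mol⁻¹)
    (constants at 90 °C)

North gives 22.2 % and leads, with east at 17.9 %, north-west at 17.9 % and south at 15.0 %. Delta's recipe with north's amount of protic impurity stays at 21.8 %, against 22.4 % for delta itself. At 120 h north holds 22.6 % with partner at 0 %, and the partner yield from delta, 22.5 %, applied to the charge of 1.05 equiv, gives 23.6 %. East's own partner yield is 17.1 %. At that yield, a neighbour of east charged with 2.60 equiv of partner should reach 44.5 %; it holds 48.1 %.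

All runs stem from a simulated flask from invented constants; scatter was added.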